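The target does not stay as it is made. In the epsilon run, charged at 24 mM, it falls from 84.5% at 20.0 s to 73.9% at 120 s while its isomer climbs, and at 80.0 s the two sum to 100% of the charge. So you can treat them as a reversible first-order pair, a two-level system with forward constant k_f and backward constant k_b. Its distance from equilibrium decays as exp(−(k_f+k_b)t), whatever amount is present.

all flasks: free catalyst 0.05 mol%
- alpha: starting material 1.5 mM; run made earlier
- epsilon: starting material 24 mM; run made earlier
- north-east: starting material 1.2 mM; time 2.5 min
- north: starting material 2.5 mM; time 2.5 min
- south-west: starting material 5.0 mM; time 2.5 min
- south: starting material 10 mM; time 2.5 min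
- north-west: starting material 20 mM; time 2.5 min

| run | time / s | target / % | isomer of the product / % |
|---|---|---|---|
| alpha | 20.0 | 30.9 | 4.0 |
| alpha | 40.0 | 47.2 | 9.9 |
| alpha | 50.0 | 53.9 | 12.6 |
| alpha | 80.0 | 63.3 | 19.6 |
| alpha | 120 | 69.7 | 23.6 |
| epsilon | 20.0 | 84.5 | 14.5 |
| epsilon | 40.0 | 77.8 | 22.4 |
| epsilon | 50.0 | 75.9 | 24.3 |
| epsilon | 80.0 | 74.4 | 25.7 |
| epsilon | 120 | 73.9 | 26.7 |

(each reading ± 0.3 percentage points)

- what was read earlier has a scatter of 0.3 percentage points, one standard deviation
- "hardly changes" means that all values lie within two and a half points (for a concentration: within two and a half percent of the largest)

- share of target in all that became target or isomer of the product for north-east, north, south-west, south, north-west, in this order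
- how that number moves from the first to the last of them (rises, then falls / falls all the way / rises all the way / falls, then rises / hardly changes)

Take the isomer's last epsilon reading as its equilibrium value. Its gap to that value shrinks from 12 percentage points at 20.0 s to 4.3 points at 40.0 s. This gives t_r = ln(2)/(k_f+k_b) = 0.222 min, the relaxation half-life, the time in which the pair halves its distance from equilibrium. The asked time is far longer than t_r, so I expect thermodynamic control, with the share S = target/(target + isomer) at its last epsilon reading, 73.5%.

A small charge at the same loading holds less catalyst and feeds more slowly, and fresh target raises S for as long as it arrives. The alpha run, charged at 1.5 mM, has 6.70% of its charge unaccounted for at 120 s, and its share there reads 74.7%, which is 1.2 points above the epsilon value. My reckoning therefore puts north-east about that far up and the other flasks near 73.5%.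

The forecast gives 74.6%, 73.8%, 73.6%, 73.6% and 73.6%, so its shape is hardly changes, on the ground that “All values sit at equilibrium within the limit”. Its plateau lies slightly above the 73.5% I read.

The flasks give 74.4%, 73.7%, 73.6%, 73.5% and 73.5%, and the shape is hardly changes.

    catalyst intermediate → free catalyst + target (k = 360 s⁻¹)
    target ⇌ isomer of the product (K = 0.360, k = 0.0150 s⁻¹)
    starting material + free catalyst → catalyst intermediate (k = 31000 M⁻¹ s⁻¹)

The asked time holds 11.3 of the relaxation half-lives read above, and the scheme puts no catalyst in that step, so t_r serves north-west and north-east alike. In north-west the way back from isomer to target holds the share up: it stands at 73.5% and drops to 11.6% with that way back removed. The way back from isomer to target holds the share up in north-east too: removing that way back takes the share there from 74.4% to 25.0%.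

The runs were generated by integration with made-up constants; scatter was added.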